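**Plan**

- Retrosynthesis: remove the N-sulfonyl helper, then cut the bond between C3 of the unsubstituted indole ring and the bis(indolyl) methine carbon, giving indole and a trans-2,3-epoxy alcohol. The epoxide goes back to an (E)-allylic alcohol, the alkenyl–C2 bond to a Stille coupling of a 2-bromoindole, and that to tryptophol.
- Enabling feature: the methine carbon sits between C2 of the 2,3-disubstituted indole ring (benzylic activation) and the secondary carbinol carbon of the propane-1,2-diol chain. This C(aryl)–C(OH) pair is the retron of an anti opening of an aryl epoxy alcohol at its benzylic carbon, and the partner is the nucleophilic C3 of an indole ring.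
- Forward order: tryptophol → O-acetate → C2-bromide → N-(2-nitrobenzenesulfonyl) (Ns) → (E)-hydroxypropenyl side chain → epoxy alcohol → fragment union with indole → N-deprotection. No new ring remains in the target; the oxirane is a temporary ring.
- Stereochemistry: one Sharpless epoxidation with D-(−)-tartrate sets both centers as (2R,3R). The carbinol center is kept; the methine center is formed by inversion in the epoxide opening, giving (1S,2S).
- Helpers: the N-Ns group (electron-withdrawing, no carbonyl oxygen to participate, removed by thiolate without touching the acetate); the acetate is installed first so the side-chain oxygen cannot cyclise onto C2 or the benzylic carbon.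

Key step: step 6

Remark: (E)-3-(tributylstannyl)prop-2-en-1-ol is taken as a purchasable reagent (otherwise one step from propargyl alcohol and Bu3SnH).

**Route**

Step 1
Reactants: 1 tryptophol [2-(1H-indol-3-yl)ethan-1-ol]
Product: 2 2-(1H-indol-3-yl)ethyl acetate
Conditions: Ac2O (1.2 equiv), pyridine, CH2Cl2, 0 °C → rt
Reagents that add atoms: acetic anhydride, CC(=O)OC(C)=O
Why: O-acylation of the primary alcohol; without DMAP or a strong base the non-basic indole N–H should stay free.

Step 2
Reactants: 2 2-(1H-indol-3-yl)ethyl acetate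
Product: 4 2-(2-bromo-1H-indol-3-yl)ethyl acetate, via 3-bromoindolenine 3 (not isolated)
Conditions: NBS (1.0 equiv), CH2Cl2, 0 °C → rt, dark; used promptly
Reagents that add atoms: N-bromosuccinimide, O=C1CCC(=O)N1Br
Why: electrophilic bromination of a 3-alkylindole at C3 gives 3, whose bromine shifts to C2 with rearomatisation; the acetate blocks the oxygen cyclisation that free tryptophol would undergo.

Step 3
Reactants: 4 2-(2-bromo-1H-indol-3-yl)ethyl acetate
Product: 6 2-[2-bromo-1-(2-nitrobenzenesulfonyl)-1H-indol-3-yl]ethyl acetate, via N-lithio bromoindole 5 (not isolated)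
Conditions: LiHMDS (1.05 equiv), THF, −78 °C; then 2-nitrobenzenesulfonyl chloride (1.1 equiv), −78 → 0 °C
Reagents that add atoms: 2-nitrobenzenesulfonyl chloride, O=[N+]([O-])c1ccccc1S(=O)(=O)Cl; LiHMDS, [Li]N([Si](C)(C)C)[Si](C)(C)C (supplies only the lithium of 5)
Why: N-sulfonylation of an indolide; the N–H is far more acidic than the acetate α-protons, so one equivalent of amide base at −78 °C should deprotonate nitrogen only.

Step 4
Reactants: 6 2-[2-bromo-1-(2-nitrobenzenesulfonyl)-1H-indol-3-yl]ethyl acetate; 7 (E)-3-(tributylstannyl)prop-2-en-1-ol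
Product: 8 2-[2-[(E)-3-hydroxyprop-1-en-1-yl]-1-(2-nitrobenzenesulfonyl)-1H-indol-3-yl]ethyl acetate
Conditions: Pd(PPh3)4 (5 mol %), CuI (10 mol %), DMF, 60 °C
Reagents that add atoms: none
Why: Stille coupling at the C2–Br bond activated by the N-sulfonyl group; the alkenyl group transfers with retention of E geometry, and the neutral conditions spare the acetate and the N–S bond.

Step 5
Reactants: 8 2-[2-[(E)-3-hydroxyprop-1-en-1-yl]-1-(2-nitrobenzenesulfonyl)-1H-indol-3-yl]ethyl acetate
Product: 9 2-[2-[(2R,3R)-3-(hydroxymethyl)oxiran-2-yl]-1-(2-nitrobenzenesulfonyl)-1H-indol-3-yl]ethyl acetate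
Conditions: Ti(OiPr)4 (0.2 equiv), D-(−)-diisopropyl tartrate (0.25 equiv), t-BuOOH (2 equiv, decane), 4 Å MS, CH2Cl2, −20 °C
Reagents that add atoms: tert-butyl hydroperoxide, CC(C)(C)OO
Why: Sharpless asymmetric epoxidation of an (E)-3-aryl allylic alcohol; by the usual facial rule the D-(−)-tartrate catalyst should give the (2R,3R)-trans-epoxy alcohol, setting both stereocenters under reagent control, while the N-sulfonyl group keeps the indole C2=C3 bond inert to the oxidant and tames the aryl epoxide.

Step 6
Reactants: 9 2-[2-[(2R,3R)-3-(hydroxymethyl)oxiran-2-yl]-1-(2-nitrobenzenesulfonyl)-1H-indol-3-yl]ethyl acetate; 10 indole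
Product: 11 2-[2-[(1S,2S)-2,3-dihydroxy-1-(1H-indol-3-yl)propyl]-1-(2-nitrobenzenesulfonyl)-1H-indol-3-yl]ethyl acetate
Conditions: indole (3 equiv), InBr3 (10 mol %), CH2Cl2, −20 °C → rt
Reagents that add atoms: none
Why: InBr3 binds the epoxide oxygen and the neighbouring primary hydroxyl of 9, and C3 of indole 10 attacks the benzylic epoxide carbon from the side opposite its C–O bond in a borderline SN2 Friedel–Crafts alkylation, followed by rearomatisation. The closest known reaction type is the Lewis acid-catalysed opening of enantiopure aryl epoxides and 3-aryl-2,3-epoxy alcohols by indoles at the benzylic carbon with inversion. No ring is closed; the temporary oxirane is opened and the 1,2-diol appears. The new bis(indolyl)methine stereocenter is controlled by the configuration of the epoxide carbon through inversion, while the carbinol center keeps its C–O bond and the geometry set in step 5. The step needs benzylic over non-benzylic attack, inversion instead of ionisation to a free cation, C3 instead of N1 attack of indole, and no internal capture: the indol-2-yl ring and the inductively deactivated neighbouring carbon direct attack to the benzylic position, the electron-withdrawing N-sulfonyl group (no carbonyl oxygen, unlike a carbamate) disfavours ionisation and neighbouring-group interception, and the acetate cannot close a pyran ring as a free side-chain hydroxyl would.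

Step 7
Reactants: 11 2-[2-[(1S,2S)-2,3-dihydroxy-1-(1H-indol-3-yl)propyl]-1-(2-nitrobenzenesulfonyl)-1H-indol-3-yl]ethyl acetate
Product: 12 colletotryptin C, 2-[2-[(1S,2S)-2,3-dihydroxy-1-(1H-indol-3-yl)propyl]-1H-indol-3-yl]ethyl acetate
Conditions: PhSH (1.5 equiv), K2CO3 (2 equiv), DMF, rt
Reagents that add atoms: none
Why: Fukuyama-type denosylation; thiolate adds at the ipso carbon of the nitroarene, SO2 is lost and the indole N–H is released, while the soft thiolate and carbonate at rt should leave the primary acetate, the diol and both non-epimerisable stereocenters untouched.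

**Compound list**

1 | tryptophol, 2-(1H-indol-3-yl)ethan-1-ol | OCCc1c[nH]c2ccccc12 | starting material
2 | 2-(1H-indol-3-yl)ethyl acetate | CC(=O)OCCc1c[nH]c2ccccc12 | intermediate
3 | 2-(3-bromo-3H-indol-3-yl)ethyl acetate (racemic bromoindolenine, formed and consumed in step 2) | CC(=O)OCCC1(Br)C=Nc2ccccc12 | intermediate
4 | 2-(2-bromo-1H-indol-3-yl)ethyl acetate | CC(=O)OCCc1c(Br)[nH]c2ccccc12 | intermediate
5 | N-lithio derivative of 4 (formed and consumed in step 3) | CC(=O)OCCc1c(Br)n([Li])c2ccccc12 | intermediate
6 | 2-[2-bromo-1-(2-nitrobenzenesulfonyl)-1H-indol-3-yl]ethyl acetate | CC(=O)OCCc1c(Br)n(S(=O)(=O)c2ccccc2[N+](=O)[O-])c2ccccc12 | intermediate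
7 | (E)-3-(tributylstannyl)prop-2-en-1-ol | CCCC[Sn](CCCC)(CCCC)/C=C/CO | starting material
8 | 2-[2-[(E)-3-hydroxyprop-1-en-1-yl]-1-(2-nitrobenzenesulfonyl)-1H-indol-3-yl]ethyl acetate | CC(=O)OCCc1c(/C=C/CO)n(S(=O)(=O)c2ccccc2[N+](=O)[O-])c2ccccc12 | intermediate
9 | 2-[2-[(2R,3R)-3-(hydroxymethyl)oxiran-2-yl]-1-(2-nitrobenzenesulfonyl)-1H-indol-3-yl]ethyl acetate | CC(=O)OCCc1c([C@H]2O[C@@H]2CO)n(S(=O)(=O)c3ccccc3[N+](=O)[O-])c3ccccc13 | intermediate
10 | indole | c1ccc2[nH]ccc2c1 | starting material
11 | 2-[2-[(1S,2S)-2,3-dihydroxy-1-(1H-indol-3-yl)propyl]-1-(2-nitrobenzenesulfonyl)-1H-indol-3-yl]ethyl acetate | CC(=O)OCCc1c([C@H](c2c[nH]c3ccccc23)[C@H](O)CO)n(S(=O)(=O)c2ccccc2[N+](=O)[O-])c2ccccc12 | intermediate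
12 | colletotryptin C, 2-[2-[(1S,2S)-2,3-dihydroxy-1-(1H-indol-3-yl)propyl]-1H-indol-3-yl]ethyl acetate | CC(=O)OCCc1c([C@H](c2c[nH]c3ccccc23)[C@H](O)CO)[nH]c2ccccc12 | target

**Count and risks**

Total steps: 7. Longest linear sequence: 7 steps (1 → 12).

Most likely to fail:

1. Step 6. The activated epoxide may ionise to a delocalised benzylic cation, eroding the stereospecificity at the methine; a hydride shift to a carbonyl compound or stalling at the crowded benzylic carbon are also possible. The fallback sets the two centers one at a time by amine catalysis. It sets out from 8 and comes back at 12. MnO2 in CH2Cl2 should oxidise 8 to the (E)-enal 2-[1-(2-nitrobenzenesulfonyl)-2-[(E)-3-oxoprop-1-en-1-yl]-1H-indol-3-yl]ethyl acetate F1. Iminium-catalysed Friedel–Crafts conjugate addition of indole 10 with the (2R,5R)-5-benzyl-2-tert-butyl-3-methylimidazolidin-4-one TFA salt should give the (S)-aldehyde 2-[2-[(1S)-1-(1H-indol-3-yl)-3-oxopropyl]-1-(2-nitrobenzenesulfonyl)-1H-indol-3-yl]ethyl acetate F2. D-Proline-catalysed α-aminoxylation with nitrosobenzene should give the (1S,2S)-α-anilinooxy aldehyde F3, reduced in the same flask with NaBH4 to the O-anilino diol F4. Denosylation as in step 7 gives the N–H O-anilino diol F5, and Zn/AcOH cleavage of the N–O bond releases 12.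

2. Step 5. The titanium Lewis acid may open the freshly formed aryl epoxide with isopropoxide or tartrate, and oxygen transfer may be slow or poorly face-selective because the alkene is twisted out of the indole plane by its two flanking substituents. The fallback sets out from 8 and comes back at 9 without a new compound: a Shi epoxidation with the D-fructose-derived ketone, Oxone and carbonate buffer in MeCN/dimethoxymethane/water at 0 °C. This is a non-directed chiral dioxirane oxidation with no Lewis acid, which for trans-aryl alkenes should give the same (R,R) epoxide.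

3. Step 2. Over-bromination, diversion of bromoindolenine 3 by water to an oxindole, and decomposition of the N–H 2-bromoindole on handling may all occur. The fallback avoids electrophilic bromination of the indole. It sets out from 2 and comes back at 4: iridium-catalysed C2–H borylation ([Ir(OMe)(cod)]2, dtbpy, B2pin2, THF, 60 °C) should give 2-[2-(4,4,5,5-tetramethyl-1,3,2-dioxaborolan-2-yl)-1H-indol-3-yl]ethyl acetate F6, and copper(II) bromide-mediated bromodeboronation (CuBr2, MeOH/H2O) then gives 4.

**Further compounds**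

F1 | step 6 | 2-[1-(2-nitrobenzenesulfonyl)-2-[(E)-3-oxoprop-1-en-1-yl]-1H-indol-3-yl]ethyl acetate | CC(=O)OCCc1c(/C=C/C=O)n(S(=O)(=O)c2ccccc2[N+](=O)[O-])c2ccccc12
F2 | step 6 | 2-[2-[(1S)-1-(1H-indol-3-yl)-3-oxopropyl]-1-(2-nitrobenzenesulfonyl)-1H-indol-3-yl]ethyl acetate | CC(=O)OCCc1c([C@H](c2c[nH]c3ccccc23)CC=O)n(S(=O)(=O)c2ccccc2[N+](=O)[O-])c2ccccc12
F3 | step 6 | 2-[2-[(1S,2S)-1-(1H-indol-3-yl)-3-oxo-2-(phenylaminooxy)propyl]-1-(2-nitrobenzenesulfonyl)-1H-indol-3-yl]ethyl acetate | CC(=O)OCCc1c([C@H](c2c[nH]c3ccccc23)[C@H](ONc2ccccc2)C=O)n(S(=O)(=O)c2ccccc2[N+](=O)[O-])c2ccccc12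
F4 | step 6 | 2-[2-[(1S,2S)-3-hydroxy-1-(1H-indol-3-yl)-2-(phenylaminooxy)propyl]-1-(2-nitrobenzenesulfonyl)-1H-indol-3-yl]ethyl acetate | CC(=O)OCCc1c([C@H](c2c[nH]c3ccccc23)[C@H](ONc2ccccc2)CO)n(S(=O)(=O)c2ccccc2[N+](=O)[O-])c2ccccc12
F5 | step 6 | 2-[2-[(1S,2S)-3-hydroxy-1-(1H-indol-3-yl)-2-(phenylaminooxy)propyl]-1H-indol-3-yl]ethyl acetate | CC(=O)OCCc1c([C@H](c2c[nH]c3ccccc23)[C@H](ONc2ccccc2)CO)[nH]c2ccccc12
F0 | step 5 | none | none
F6 | step 2 | 2-[2-(4,4,5,5-tetramethyl-1,3,2-dioxaborolan-2-yl)-1H-indol-3-yl]ethyl acetate | CC(=O)OCCc1c(B2OC(C)(C)C(C)(C)O2)[nH]c2ccccc12
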